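**Strategy.** The plan makes ring B (C5–C6–C7–C8–C9–C10) one carbon too large and lets the surplus atom leave as the acetate. A bromonium-induced polyene cyclisation, steered by one carbinol centre (Ca), sets C1, C10, C5 and C4 of ring A. Metathesis then closes a cycloheptene in which Ca sits between C5 and C6. After oxidation and methyl addition (giving a trans-fused 6–7 tertiary allylic alcohol), the key step shifts C5 from Ca to C6 in a bromonium-triggered semipinacol rearrangement. The seven-membered ring contracts to ring B and Ca becomes an acetyl group on C6. The step exploits the C6 acetoxy group flanked by C5 and C7: cuprate addition places isopropyl axially on C7, and Baeyer–Villiger oxidation converts acetyl into acetate.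

Key step: step 11

Remark: eudesmane numbering is used (C1 = CHBr, C4 = carbinol carbon, C5/C10 = ring fusion, C6 = CHOAc, C7 = CH-i-Pr). Ca is the extra carbon. α is the face of H-5 and β is the face of the C10 methyl group.

Step 1
Reactants: 1 geranyl acetate
Product: 2 (2E,6E)-8-hydroxy-3,7-dimethylocta-2,6-dien-1-yl acetate
Conditions: SeO2 (cat.), t-BuOOH, salicylic acid (cat.), CH2Cl2, rt
Reagents that add atoms: tert-butyl hydroperoxide, CC(C)(C)OO (oxygen relayed through SeO2, O=[Se]=O)
Why: Riley-type allylic oxidation (ene reaction, then [2,3]-shift) should attack the more electron-rich distal alkene at its (E)-methyl group, so the future C9 is functionalised with the 6E geometry kept.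

Step 2
Reactants: 2 (2E,6E)-8-hydroxy-3,7-dimethylocta-2,6-dien-1-yl acetate
Product: 3 (2E,6E)-8-bromo-3,7-dimethylocta-2,6-dien-1-yl acetate
Conditions: CBr4, PPh3, CH2Cl2, 0 °C
Reagents that add atoms: carbon tetrabromide, BrC(Br)(Br)Br
Why: The Appel reaction should convert the primary allylic alcohol into the bromide by SN2 without allylic shift and without touching the acetate.

Step 3
Reactants: 3 (2E,6E)-8-bromo-3,7-dimethylocta-2,6-dien-1-yl acetate
Product: 4 (2E,6E)-3,7-dimethylundeca-2,6,10-trien-1-ol
Conditions: allylMgBr (3.3 equiv), Et2O/THF, −20 °C to rt; aq NH4Cl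
Reagents that add atoms: allylmagnesium bromide, C=CC[Mg]Br
Why: Allyl Grignard coupling at the unhindered primary allylic bromide (SN2) should build the C8–C9 bond, and the excess reagent cleaves the acetate in the same operation, with both E-alkenes untouched.

Step 4
Reactants: 4 (2E,6E)-3,7-dimethylundeca-2,6,10-trien-1-ol
Product: 5 (2E,6E)-3,7-dimethylundeca-2,6,10-trienal
Conditions: MnO2, CH2Cl2, rt
Reagents that add atoms: none
Why: MnO2 should oxidise the allylic alcohol to the enal under neutral conditions without E/Z isomerisation.

Step 5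
Reactants: 5 (2E,6E)-3,7-dimethylundeca-2,6,10-trienal
Product: 7 tert-butyl (3S,4E,8E)-5,9-dimethyltrideca-1,4,8,12-tetraen-3-yl carbonate, via zinc alkoxide 6 (not isolated)
Conditions: vinylMgBr, ZnCl2, TEEDA, (−)-MIB (10 mol %), toluene/hexane, −20 to 0 °C; then Boc2O, DMAP (cat.), rt
Reagents that add atoms: vinylmagnesium bromide, C=C[Mg]Br; di-tert-butyl dicarbonate, CC(C)(C)OC(=O)OC(=O)OC(C)(C)C
Why: In this amino-alcohol-catalysed enantioselective alkenylzinc addition, (−)-MIB should direct vinyl to the Si face of the enal and set Ca as (S), and the zinc alkoxide is acylated in the flask.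

Step 6
Reactants: 7 tert-butyl (3S,4E,8E)-5,9-dimethyltrideca-1,4,8,12-tetraen-3-yl carbonate
Product: 8 bicyclic bromo carbonate (ring A trans-fused at C4–C5 to a 1,3-dioxan-2-one; 1β-Br equatorial, 10β-CH3 axial, 10α-but-3-enyl, 5α-H, 4β-CH3, O on C4 α, Ca with β-H and an equatorial vinyl group)
Conditions: Et2SBr·SbCl5Br (1.05 equiv), MeNO2, −25 °C, 5 min; aq Na2SO3/NaHCO3
Reagents that add atoms: bromodiethylsulfonium bromopentachloroantimonate, CC[S+](Br)CC.Cl[Sb-](Cl)(Cl)(Cl)(Cl)Br
Why: In this bromonium-induced cation–π cyclisation Br+ should take the most electron-rich C1=C10 alkene, C5 attacks C10 through a chair 6-endo transition state and the carbonate carbonyl traps C4 with loss of isobutene, so both E-alkenes add anti (Br, O-4 and Ca equatorial; C10-CH3 and H-5 axial), while Ca selects the alkene face because only with Ca–H eclipsing the C4 methyl group (allylic 1,3-strain) does the vinyl group end equatorial, and reversible Br+ transfer feeds this pathway.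

Step 7
Reactants: 8 bicyclic bromo carbonate
Product: 9 tricyclic allylic carbonate (ring A, cycloheptene C5–Ca–C6=C7–C8–C9–C10 and the six-membered carbonate O4–CO–O–Ca; 1β-Br, 4β-CH3, 5α-H, 10β-CH3, Ca-H β)
Conditions: second-generation Grubbs catalyst (5 mol %), CH2Cl2 (high dilution), reflux
Reagents that add atoms: none
Why: Ring-closing metathesis of the two monosubstituted alkenes, which sit on equatorial, mutually gauche substituents of C5 and C10, should close the trans-fused cycloheptene with loss of ethene and touch no stereocentre.

Step 8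
Reactants: 9 tricyclic allylic carbonate
Product: 10 allylic diol (4α-OH, Ca α-OH, C6=C7)
Conditions: K2CO3 (cat.), MeOH, 0 °C to rt
Reagents that add atoms: none
Why: Base-catalysed transesterification should remove the cyclic carbonate as dimethyl carbonate under conditions that leave the neopentyl secondary bromide alone.

Step 9
Reactants: 10 allylic diol
Product: 11 cycloheptenone (Ca=O conjugated with C6=C7; 4α-OH)
Conditions: MnO2, CH2Cl2, rt
Reagents that add atoms: none
Why: MnO2 should oxidise only the allylic secondary alcohol at Ca, and the neutral medium spares the aldol-type C4-hydroxy ketone and the C5 centre.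

Step 10
Reactants: 11 cycloheptenone
Product: 12 tertiary allylic alcohol (Ca: α-CH3 pseudo-equatorial, β-OH pseudo-axial; C6=C7; 4α-OH)
Conditions: MeLi (2.5 equiv), THF, −78 °C; aq NH4Cl
Reagents that add atoms: methyllithium, [Li]C
Why: MeLi should add 1,2 to the enone from the α face, because the β face of Ca is flanked by the axial methyl groups on C4 and C10, and the low temperature keeps the lithium aldolate from retro-aldol cleavage.

Step 11
Reactants: 12 tertiary allylic alcohol
Product: 14 6-acetyl-Δ6-octalin (ring B with C6=C7, acetyl on C6; 1β-Br, 4α-OH, 4β-CH3, 5α-H, 10β-CH3), via dibromo ketone 13 (not isolated)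
Conditions: NBS, CH2Cl2, −20 to 0 °C; then DBU, rt
Reagents that add atoms: none
Why: NBS, steered by the pseudo-axial β-hydroxyl on Ca (hydrogen bond or transient hypobromite), should form the bromonium ion on the β face of C6=C7; in the chair cycloheptene the ring bond Ca–C5 then lies antiperiplanar to the C6–Br bond, so C5 shifts from Ca to C6 while the hydroxyl oxygen becomes the acetyl carbonyl, and DBU removes HBr from the β-bromo ketone 13 by E1cB. The closest known reaction type is the halonium-induced semipinacol rearrangement of tertiary allylic alcohols, here run in the ring-contracting sense. No ring is closed by cyclisation: ring B (C5–C6–C7–C8–C9–C10) forms by a suprafacial 1,2-alkyl shift through a three-centre transition state, and the seven-membered ring loses Ca. C5 migrates with retention, so the trans ring fusion from step 6 is kept, and the two transient centres C6 and C7 of 13 (with its strained axial acetyl group) are erased by the elimination, so no permanent new stereocentre has to be controlled. The step needs migration of C5 rather than of the methyl group or oxirane closure by the hydroxyl; the methyl group is pseudo-equatorial, gauche to the breaking C6–Br bond and a poorer migrating group, and the hydroxyl is syn to the bromonium ion and cannot attack from the rear. It also needs chemoselectivity, which is secured because C6=C7 is the only alkene and the neopentyl C1 bromide and the C4 alcohol are inert to NBS and DBU.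

Step 12
Reactants: 14 6-acetyl-Δ6-octalin
Product: 15 6α-acetyl-7α-isopropyl decalin (1β-Br, 4α-OH, 4β-CH3, 5α-H, 10β-CH3)
Conditions: i-PrMgCl (4.4 equiv), CuBr·SMe2 (2.2 equiv), THF, −78 to −40 °C; aq NH4Cl; then K2CO3 (cat.), MeOH, rt
Reagents that add atoms: isopropylmagnesium chloride, CC(C)[Mg]Cl
Why: Organocuprate conjugate addition should follow the stereoelectronically preferred axial path onto the half-chair of ring B, which at C7 is the open α face, and base equilibration then places the acetyl group equatorial (α) at C6, since the β position is syn-axial to the methyl groups on C4 and C10.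

Step 13
Reactants: 15 6α-acetyl-7α-isopropyl decalin
Product: 16 austradiol acetate
Conditions: mCPBA, CH2Cl2, rt
Reagents that add atoms: 3-chloroperbenzoic acid, OOC(=O)c1cccc(Cl)c1
Why: In the Baeyer–Villiger oxidation the secondary carbon C6 should migrate in preference to methyl and with retention, so the 6α-acetate forms directly while the tertiary C4 alcohol and the bromide are left untouched.

**Compound list**

1 | geranyl acetate, (2E)-3,7-dimethylocta-2,6-dien-1-yl acetate | CC(C)=CCC/C(C)=C/COC(C)=O | starting material
2 | (2E,6E)-8-hydroxy-3,7-dimethylocta-2,6-dien-1-yl acetate | OC/C(C)=C/CC/C(C)=C/COC(C)=O | intermediate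
3 | (2E,6E)-8-bromo-3,7-dimethylocta-2,6-dien-1-yl acetate | BrC/C(C)=C/CC/C(C)=C/COC(C)=O | intermediate
4 | (2E,6E)-3,7-dimethylundeca-2,6,10-trien-1-ol | C=CCC/C(C)=C/CC/C(C)=C/CO | intermediate
5 | (2E,6E)-3,7-dimethylundeca-2,6,10-trienal | C=CCC/C(C)=C/CC/C(C)=C/C=O | intermediate
6 | vinylzinc (3S,4E,8E)-5,9-dimethyltrideca-1,4,8,12-tetraen-3-olate (zinc alkoxide, not isolated) | C=CCC/C(C)=C/CC/C(C)=C/[C@H](C=C)O[Zn]C=C | intermediate
7 | tert-butyl (3S,4E,8E)-5,9-dimethyltrideca-1,4,8,12-tetraen-3-yl carbonate | C=CCC/C(C)=C/CC/C(C)=C/[C@H](C=C)OC(=O)OC(C)(C)C | intermediate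
8 | bicyclic bromo carbonate (1β-Br, 10β-CH3, 10α-butenyl, 5α-H, 4β-CH3, carbonate on O4 and O–Ca, vinyl equatorial on Ca) | O=C1O[C@@H](C=C)[C@H]2[C@](C)(O1)CC[C@@H](Br)[C@]2(C)CCC=C | intermediate
9 | tricyclic allylic carbonate (trans-fused cyclohexane/cycloheptene, C6=C7) | O=C3O[C@H]1C=CCC[C@@]2(C)[C@H](Br)CC[C@@](C)(O3)[C@H]12 | intermediate
10 | allylic diol (4α-OH, Ca α-OH) | O[C@H]1C=CCC[C@@]2(C)[C@H](Br)CC[C@@](C)(O)[C@H]12 | intermediate
11 | cycloheptenone (Ca=O, C6=C7, 4α-OH) | O=C1C=CCC[C@@]2(C)[C@H](Br)CC[C@@](C)(O)[C@H]12 | intermediate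
12 | tertiary allylic alcohol (Ca: α-CH3, β-OH) | C[C@@]1(O)C=CCC[C@@]2(C)[C@H](Br)CC[C@@](C)(O)[C@H]12 | intermediate
13 | 6β-acetyl-1β,7β-dibromo decalin (dibromo ketone, not isolated) | CC(=O)[C@@H]1[C@H](Br)CC[C@@]2(C)[C@H](Br)CC[C@@](C)(O)[C@H]12 | intermediate
14 | 6-acetyl-Δ6-octalin (1β-Br, 4α-OH) | CC(=O)C1=CCC[C@@]2(C)[C@H](Br)CC[C@@](C)(O)[C@H]12 | intermediate
15 | 6α-acetyl-7α-isopropyl decalin (1β-Br, 4α-OH) | CC(=O)[C@H]1[C@@H](C(C)C)CC[C@@]2(C)[C@H](Br)CC[C@@](C)(O)[C@H]12 | intermediate
16 | austradiol acetate, (1R,4R,5S,6S,7R,10R)-6-acetoxy-1-bromoeudesman-4-ol | CC(=O)O[C@H]1[C@@H](C(C)C)CC[C@@]2(C)[C@H](Br)CC[C@@](C)(O)[C@H]12 | target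

Total step count: 13. Longest linear sequence: 13 steps, from geranyl acetate.

**Steps most likely to fail**

Step 11. Delivery of Br+ to the α face would put the hydroxyl group, not the Ca–C5 bond, antiperiplanar to the breaking bond and divert material into oxirane closure. Ionisation of the crowded tertiary allylic alcohol is a second drain. The fallback sets out from 12 and comes back at 14, and it replaces the halonium by an oxygen leaving group whose face is fixed by metal-alkoxide delivery. Hydroxyl-directed epoxidation (VO(acac)2, t-BuOOH, CH2Cl2) should give the syn (β) epoxy alcohol F1. BF3·OEt2 at −78 °C should open the oxirane at C6 with the same shift of C5, giving the aldol-type 7β-hydroxy ketone F2. Mesylation (MsCl, Et3N) followed by DBU then eliminates to 14.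

Step 6. The relay of chirality from Ca may be poor if Br+ delivery to the two faces of C1=C10 is not reversible, and the bis-allylic carbonate may ionise before cyclisation. The fallback sets out from 7 and comes back at 8, and it fixes the bromonium face independently. Shi epoxidation of the C1=C10 alkene, using the enantiomer of the fructose-derived ketone with Oxone, should give the (S,S)-epoxide F3. Li2NiBr4 in THF should open it at the secondary carbon with inversion to the bromohydrin F4. Acid ionisation of the tertiary alcohol (TfOH cat., MeNO2, −25 °C) should regenerate a configurationally defined bromonium ion by bromine participation, which cyclises to 8.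

Step 5. Salt-promoted background addition may erode the enantiomeric purity, and acylation of the zinc alkoxide may be slow. The fallback sets out from 5 and comes back at 7, and it uses an enzyme instead of a chiral catalyst. VinylMgBr in THF should give the racemic dienol F5. A lipase (Candida antarctica lipase B, vinyl acetate, hexane) should acylate the (R)-enantiomer to the acetate F7, following the Kazlauskas rule with vinyl as the medium group, and leave the (S)-alcohol F6. After separation, F6 is converted with Boc2O/DMAP into 7.

Further compounds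
F1 | step 11 | syn (β) 6,7-epoxy alcohol of 12 | C[C@@]1(O)[C@@H]3O[C@@H]3CC[C@@]2(C)[C@H](Br)CC[C@@](C)(O)[C@H]12
F2 | step 11 | 6β-acetyl-7β-hydroxy decalin (1β-Br, 4α-OH) | CC(=O)[C@@H]1[C@H](O)CC[C@@]2(C)[C@H](Br)CC[C@@](C)(O)[C@H]12
F3 | step 6 | tert-butyl (3S,4E)-7-[(2S,3S)-3-(but-3-en-1-yl)-3-methyloxiran-2-yl]-5-methylhepta-1,4-dien-3-yl carbonate | C=CCC[C@]1(C)O[C@H]1CC/C(C)=C/[C@H](C=C)OC(=O)OC(C)(C)C
F4 | step 6 | tert-butyl (3S,4E,8R,9S)-8-bromo-9-hydroxy-5,9-dimethyltrideca-1,4,12-trien-3-yl carbonate | C=CCC[C@](C)(O)[C@H](Br)CC/C(C)=C/[C@H](C=C)OC(=O)OC(C)(C)C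
F5 | step 5 | racemic (4E,8E)-5,9-dimethyltrideca-1,4,8,12-tetraen-3-ol | C=CCC/C(C)=C/CC/C(C)=C/C(O)C=C
F6 | step 5 | (3S,4E,8E)-5,9-dimethyltrideca-1,4,8,12-tetraen-3-ol | C=CCC/C(C)=C/CC/C(C)=C/[C@H](C=C)O
F7 | step 5 | (3R,4E,8E)-5,9-dimethyltrideca-1,4,8,12-tetraen-3-yl acetate | C=CCC/C(C)=C/CC/C(C)=C/[C@@H](C=C)OC(C)=O
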